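**Retrosynthetic overview**
- The target comes from its 2-O-TES, 8-hydroxy precursor by angeloylation and desilylation; the last three steps only unmask and acylate.
- Both rings come from one closure of the C6–C7 bond (the farnesyl C1–C10 bond made by the cyclase): an acyclic (2E,6Z)-farnesane-type enal carrying a 2-(chloromethyl)acrylate is closed with CrCl2. The ten-membered ring forms first, then the 6,12-γ-lactone in the same flask.
- The seco-chain comes from a C9–C10 bond: chelation-controlled addition of a Z-alkenylmagnesium (C1–C6, C10, Me-14, Me-15) to an α-PMB-oxy aldehyde (C7–C9, C11–C13), with the acetate put on in the quench.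
- The alkenyl iodide comes from an enantioselective vinylogous Mukaiyama aldol on (Z)-3-iodobut-2-enal (sets C2). The aldehyde comes from a Pd-catalysed asymmetric etherification of butadiene monoepoxide (sets C8), vinylalumination, SN2′ chlorination and ozonolysis.

Assumption: locants follow germacrane numbering (C6 carries the lactone oxygen, C7 carries C11), and the catalyst or ligand antipode used in steps 4 and 7 is the one that gives the configuration stated.

**Step 1**
Reactants: 1 but-2-yn-1-ol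
Product: 3 (Z)-3-iodobut-2-en-1-ol, via cyclic alkenylalanate 2 (not isolated)
Conditions: NaAlH2(OCH2CH2OCH3)2 (1.5 equiv), Et2O, 0 °C to rt; then I2, −78 to 0 °C
Reagents that add atoms: iodine, II
Why: Hydroxyl-directed trans-hydroalumination of the propargylic alcohol leaves aluminium on C3 in a five-membered alanate, and iodinolysis with retention gives only the Z iodoalkene (hydroalumination–iodination).

**Step 2**
Reactants: 3 (Z)-3-iodobut-2-en-1-ol
Product: 4 (Z)-3-iodobut-2-enal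
Conditions: MnO2 (15 equiv), CH2Cl2, rt, dark; used at once
Reagents that add atoms: none
Why: MnO2 oxidises the allylic alcohol under neutral conditions that leave the C–I bond and the Z geometry untouched (allylic oxidation).

**Step 3**
Reactants: 5 ethyl 3-methylbut-2-enoate
Product: 7 tert-butyl[(1-ethoxy-3-methylbuta-1,3-dien-1-yl)oxy]dimethylsilane, via lithium dienolate 6 (not isolated)
Conditions: LiN(iPr)2 (1.1 equiv), THF, −78 °C; TBSCl, DMPU, −78 °C to rt
Reagents that add atoms: tert-butyldimethylsilyl chloride, CC(C)(C)[Si](C)(C)Cl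
Why: Kinetic γ-deprotonation of the senecioate and O-silylation of the extended enolate give the silyl dienol ether that serves as the C3–C6/C15 nucleophile (silyl ketene acetal formation).

**Step 4**
Reactants: 4 (Z)-3-iodobut-2-enal, 7 tert-butyl[(1-ethoxy-3-methylbuta-1,3-dien-1-yl)oxy]dimethylsilane
Product: 9 ethyl (2E,5S,6Z)-5-hydroxy-7-iodo-3-methylocta-2,6-dienoate, via trichlorosilyl ether 8 (not isolated)
Conditions: SiCl4 (1.1 equiv), Denmark binaphthyldiamine bisphosphoramide (2 mol %, antipode for Si-face attack), iPr2NEt (10 mol %), CH2Cl2, −78 °C; aq. NaHCO3 work-up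
Reagents that add atoms: none
Why: In this Lewis-base-activated SiCl4 vinylogous Mukaiyama aldol (Denmark) the dienol ether attacks through its γ-carbon to give the E-enoate, and the chiral phosphoramide-bound silyl cation directs Si-face attack on the enal so that the new carbinol (C2 of the target) is S.

**Step 5**
Reactants: 9 ethyl (2E,5S,6Z)-5-hydroxy-7-iodo-3-methylocta-2,6-dienoate
Product: 10 (2E,5S,6Z)-7-iodo-3-methylocta-2,6-diene-1,5-diol
Conditions: iBu2AlH (3.5 equiv), CH2Cl2, −78 °C; aq. KNaC4H4O6 work-up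
Reagents that add atoms: none
Why: iBu2AlH reduces the enoate 1,2 to the allylic alcohol at −78 °C without touching the alkenyl iodide or either double-bond geometry (ester reduction).

**Step 6**
Reactants: 10 (2E,5S,6Z)-7-iodo-3-methylocta-2,6-diene-1,5-diol
Product: 11 (2E,5S,6Z)-7-iodo-3-methyl-1,5-bis[(triethylsilyl)oxy]octa-2,6-diene
Conditions: Et3SiCl (2.4 equiv), imidazole, DMF, 0 °C
Reagents that add atoms: chlorotriethylsilane, CC[Si](Cl)(CC)CC
Why: Both hydroxyls are protected as TES ethers that survive t-BuLi and can later be told apart, because only a primary TES ether is cleaved under Swern conditions (silyl ether protection).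

**Step 7**
Reactants: 12 2-vinyloxirane (racemic)
Product: 13 (2S)-2-[(4-methoxybenzyl)oxy]but-3-en-1-ol
Conditions: 4-methoxybenzyl alcohol (1.1 equiv), Pd2(dba)3·CHCl3 (1 mol %), DACH-phenyl Trost ligand (3 mol %, antipode giving the 2S ether), Et3B (1 mol %), CH2Cl2, rt
Reagents that add atoms: 4-methoxybenzyl alcohol, COc1ccc(CO)cc1
Why: In this Trost dynamic kinetic asymmetric allylic etherification the π-allyl palladium complexes from the racemic epoxide interconvert, boron-tethered delivery of the alkoxide gives the branched ether, and the ligand sets the future C8 centre (S here, R from compound 20 on only through a priority change).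

**Step 8**
Reactants: 13 (2S)-2-[(4-methoxybenzyl)oxy]but-3-en-1-ol
Product: 14 (2S)-2-[(4-methoxybenzyl)oxy]but-3-enal
Conditions: Dess–Martin periodinane (1.3 equiv), NaHCO3, CH2Cl2, 0 °C; crude used within 1 h
Reagents that add atoms: none
Why: Buffered Dess–Martin oxidation gives the α-alkoxy β,γ-unsaturated aldehyde without base, so the stereocentre and the position of the alkene are preserved (alcohol oxidation).

**Step 9**
Reactants: 14 (2S)-2-[(4-methoxybenzyl)oxy]but-3-enal, 15 methyl propiolate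
Product: 17 methyl (4S)-3-hydroxy-4-[(4-methoxybenzyl)oxy]-2-methylidenehex-5-enoate, via vinylalane 16 (not isolated)
Conditions: iBu2AlH (1.5 equiv), N-methylmorpholine N-oxide (1.5 equiv), THF, 0 °C, then 15; then 14, 0 °C to rt
Reagents that add atoms: none
Why: Hydroalumination of the propiolate gives the α-aluminated acrylate, which adds to the aldehyde as a base-free Morita–Baylis–Hillman surrogate (Ramachandran vinylalumination), so C8 is not epimerised; the new C7 carbinol forms as a mixture that is erased in step 10.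

**Step 10**
Reactants: 17 methyl (4S)-3-hydroxy-4-[(4-methoxybenzyl)oxy]-2-methylidenehex-5-enoate
Product: 19 methyl (2Z,4S)-2-(chloromethyl)-4-[(4-methoxybenzyl)oxy]hexa-2,5-dienoate, via allylic mesylate 18 (not isolated)
Conditions: MsCl (1.3 equiv), Et3N (1.5 equiv), CH2Cl2, 0 °C to rt
Reagents that add atoms: methanesulfonyl chloride, CS(=O)(=O)Cl
Why: The allylic mesylate undergoes SN2′ displacement by chloride to the trisubstituted enoate with C8 cis to CH2Cl (2Z), which removes the C7 carbinol centre and installs the allyl halide (allylic transposition of a Morita–Baylis–Hillman adduct).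

**Step 11**
Reactants: 19 methyl (2Z,4S)-2-(chloromethyl)-4-[(4-methoxybenzyl)oxy]hexa-2,5-dienoate
Product: 21 methyl (2Z,4R)-2-(chloromethyl)-4-[(4-methoxybenzyl)oxy]-5-oxopent-2-enoate, via ozonide 20 (not isolated)
Conditions: O3, CH2Cl2, −78 °C (Sudan Red 7B end-point); Me2S, −78 °C to rt; used crude
Reagents that add atoms: ozone, [O-][O+]=O
Why: Ozone cleaves the electron-rich monosubstituted alkene far faster than the electron-poor chloromethyl acrylate, and neutral Me2S reduction of the ozonide gives the α-PMB-oxy aldehyde with C8 intact (chemoselective ozonolysis).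

**Step 12**
Reactants: 11 (2E,5S,6Z)-7-iodo-3-methyl-1,5-bis[(triethylsilyl)oxy]octa-2,6-diene, 21 methyl (2Z,4R)-2-(chloromethyl)-4-[(4-methoxybenzyl)oxy]-5-oxopent-2-enoate
Product: 25 methyl (2Z,4R,5R,6Z,8S,10E)-5-acetoxy-2-(chloromethyl)-4-[(4-methoxybenzyl)oxy]-6,10-dimethyl-8,12-bis[(triethylsilyl)oxy]dodeca-2,6,10-trienoate, via alkenyllithium 22 (not isolated), via alkenylmagnesium bromide 23 (not isolated), via bromomagnesium alkoxide 24 (not isolated)
Conditions: 11, t-BuLi (2.0 equiv), Et2O, −78 °C; MgBr2·OEt2 (1.5 equiv), −78 °C; 21 (1.1 equiv) in CH2Cl2, −78 °C; then AcCl (3 equiv), −78 to 0 °C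
Reagents that add atoms: acetyl chloride, CC(=O)Cl
Why: Iodine–lithium exchange with retention of the Z geometry, transmetalation to magnesium and Cram-chelate addition (magnesium bridges the aldehyde oxygen and the α-OPMB oxygen, the alkenyl group attacks anti to the C7 substituent) give the 8,9-syn (9R) alkoxide, which AcCl traps as the acetate before it can displace the allylic chloride.

**Step 13**
Reactants: 25 methyl (2Z,4R,5R,6Z,8S,10E)-5-acetoxy-2-(chloromethyl)-4-[(4-methoxybenzyl)oxy]-6,10-dimethyl-8,12-bis[(triethylsilyl)oxy]dodeca-2,6,10-trienoate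
Product: 27 methyl (2Z,4R,5R,6Z,8S,10E)-5-acetoxy-2-(chloromethyl)-4-[(4-methoxybenzyl)oxy]-6,10-dimethyl-12-oxo-8-[(triethylsilyl)oxy]dodeca-2,6,10-trienoate, via alkoxysulfonium chloride 26 (not isolated)
Conditions: (COCl)2 (2.2 equiv), DMSO (4.5 equiv), CH2Cl2, −78 to −40 °C; iPr2NEt (6 equiv), −78 to 0 °C
Reagents that add atoms: none
Why: Under Swern conditions the chlorosulfonium salt cleaves only the primary allylic TES ether and oxidises it in the same flask to the E-enal, while the secondary TES ether, PMB ether, acetate and allylic chloride are inert (direct Swern oxidation of a primary silyl ether).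

**Step 14**
Reactants: 27 methyl (2Z,4R,5R,6Z,8S,10E)-5-acetoxy-2-(chloromethyl)-4-[(4-methoxybenzyl)oxy]-6,10-dimethyl-12-oxo-8-[(triethylsilyl)oxy]dodeca-2,6,10-trienoate
Product: 30 (3aS,4R,5R,6Z,8S,10E,11aR)-4-[(4-methoxybenzyl)oxy]-6,10-dimethyl-3-methylidene-2-oxo-8-[(triethylsilyl)oxy]-2,3,3a,4,5,8,9,11a-octahydrocyclodeca[b]furan-5-yl acetate, via allylchromium dichloride 28 (not isolated), via chromium alkoxide 29 (not isolated)
Conditions: CrCl2 (8 equiv), LiI (0.2 equiv), THF/DMF 5:1, 27 added over 10 h to 0.002 M, 25 °C; then 50 °C, 2 h; aq. NH4Cl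
Reagents that add atoms: none
Why: In this intramolecular Nozaki–Hiyama (Barbier-type) allylation–lactonisation CrCl2 turns the allylic chloride into an allylchromium species that attacks the enal through C7 (SE2′) in a chair-like transition state, closing the ten-membered ring at the C6–C7 bond where the cyclase joins farnesyl C1 to C10; C6 approaches the C7 face anti to the C8–OPMB bond (C8–H eclipsing the alkene) to set 7S, the E,Z-diene tether is expected to hold C5 and C8 pseudo-equatorial so that H6 and H7 are anti (6R), and the chromium alkoxide then acylates with the neighbouring ester to give the trans-fused 6,12-lactone and the exocyclic methylene.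

**Step 15**
Reactants: 30 (3aS,4R,5R,6Z,8S,10E,11aR)-4-[(4-methoxybenzyl)oxy]-6,10-dimethyl-3-methylidene-2-oxo-8-[(triethylsilyl)oxy]-2,3,3a,4,5,8,9,11a-octahydrocyclodeca[b]furan-5-yl acetate
Product: 31 (3aR,4R,5R,6Z,8S,10E,11aR)-4-hydroxy-6,10-dimethyl-3-methylidene-2-oxo-8-[(triethylsilyl)oxy]-2,3,3a,4,5,8,9,11a-octahydrocyclodeca[b]furan-5-yl acetate
Conditions: DDQ (1.5 equiv), CH2Cl2/pH 7 phosphate buffer 10:1, 0 °C
Reagents that add atoms: none
Why: DDQ oxidises the electron-rich p-methoxybenzyl ether to its oxocarbenium ion, which water hydrolyses to free 8-OH, while the TES ether, acetate, lactone and alkenes are untouched under buffered conditions (oxidative PMB cleavage; the 3a descriptor changes by priority only).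

**Step 16**
Reactants: 31 (3aR,4R,5R,6Z,8S,10E,11aR)-4-hydroxy-6,10-dimethyl-3-methylidene-2-oxo-8-[(triethylsilyl)oxy]-2,3,3a,4,5,8,9,11a-octahydrocyclodeca[b]furan-5-yl acetate
Product: 32 (3aS,4R,5R,6Z,8S,10E,11aR)-5-acetoxy-6,10-dimethyl-3-methylidene-2-oxo-8-[(triethylsilyl)oxy]-2,3,3a,4,5,8,9,11a-octahydrocyclodeca[b]furan-4-yl (2Z)-2-methylbut-2-enoate
Conditions: angelic acid (3 equiv), 2,4,6-trichlorobenzoyl chloride (3 equiv), Et3N (6 equiv), toluene, rt, 2 h; then 31, 80 °C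
Reagents that add atoms: angelic acid, C/C=C(/C)C(=O)O
Why: Acylation through the preformed angelic 2,4,6-trichlorobenzoic anhydride without DMAP esterifies the hindered 8-OH while keeping the Z geometry, since no nucleophilic catalyst is present to isomerise the angelate to the tiglate (Yamaguchi-type mixed-anhydride esterification).

**Step 17**
Reactants: 32 (3aS,4R,5R,6Z,8S,10E,11aR)-5-acetoxy-6,10-dimethyl-3-methylidene-2-oxo-8-[(triethylsilyl)oxy]-2,3,3a,4,5,8,9,11a-octahydrocyclodeca[b]furan-4-yl (2Z)-2-methylbut-2-enoate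
Product: 33 (3aS,4R,5R,6Z,8S,10E,11aR)-5-acetoxy-8-hydroxy-6,10-dimethyl-3-methylidene-2-oxo-2,3,3a,4,5,8,9,11a-octahydrocyclodeca[b]furan-4-yl (2Z)-2-methylbut-2-enoate
Conditions: HF·pyridine, pyridine, THF, 0 °C
Reagents that add atoms: none
Why: Buffered HF·pyridine removes the secondary TES ether through Si–F bond formation without touching the two esters or the α-methylene lactone, giving the target with its five stereocentres as set in steps 4, 7, 12 and 14 (fluoride desilylation).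

**Compound list**
1 | but-2-yn-1-ol | CC#CCO | starting material
2 | sodium 3-methyl-2,2-bis(2-methoxyethoxy)-2,5-dihydro-1,2-oxaaluminol-2-uide (cyclic alkenylalanate, not isolated) | CC1=CCO[Al-]1(OCCOC)OCCOC.[Na+] | intermediate
3 | (Z)-3-iodobut-2-en-1-ol | C/C(I)=C/CO | intermediate
4 | (Z)-3-iodobut-2-enal | C/C(I)=C/C=O | intermediate
5 | ethyl 3-methylbut-2-enoate | CCOC(=O)C=C(C)C | starting material
6 | lithium 1-ethoxy-3-methylbuta-1,3-dien-1-olate (not isolated) | C=C(C)C=C(OCC)O[Li] | intermediate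
7 | tert-butyl[(1-ethoxy-3-methylbuta-1,3-dien-1-yl)oxy]dimethylsilane | C=C(C)C=C(OCC)O[Si](C)(C)C(C)(C)C | intermediate
8 | ethyl (2E,5S,6Z)-7-iodo-3-methyl-5-[(trichlorosilyl)oxy]octa-2,6-dienoate (not isolated) | CCOC(=O)/C=C(\C)C[C@H](O[Si](Cl)(Cl)Cl)/C=C(/C)I | intermediate
9 | ethyl (2E,5S,6Z)-5-hydroxy-7-iodo-3-methylocta-2,6-dienoate | CCOC(=O)/C=C(\C)C[C@H](O)/C=C(/C)I | intermediate
10 | (2E,5S,6Z)-7-iodo-3-methylocta-2,6-diene-1,5-diol | OC/C=C(\C)C[C@H](O)/C=C(/C)I | intermediate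
11 | (2E,5S,6Z)-7-iodo-3-methyl-1,5-bis[(triethylsilyl)oxy]octa-2,6-diene | CC[Si](CC)(CC)OC/C=C(\C)C[C@H](O[Si](CC)(CC)CC)/C=C(/C)I | intermediate
12 | 2-vinyloxirane (racemic butadiene monoepoxide) | C=CC1CO1 | starting material
13 | (2S)-2-[(4-methoxybenzyl)oxy]but-3-en-1-ol | C=C[C@H](OCc1ccc(OC)cc1)CO | intermediate
14 | (2S)-2-[(4-methoxybenzyl)oxy]but-3-enal | C=C[C@H](OCc1ccc(OC)cc1)C=O | intermediate
15 | methyl propiolate | C#CC(=O)OC | starting material
16 | methyl 2-(diisobutylalumanyl)prop-2-enoate (vinylalane, not isolated) | COC(=O)C(=C)[Al](CC(C)C)CC(C)C | intermediate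
17 | methyl (4S)-3-hydroxy-4-[(4-methoxybenzyl)oxy]-2-methylidenehex-5-enoate (both C3 epimers) | C=C[C@H](OCc1ccc(OC)cc1)C(O)C(=C)C(=O)OC | intermediate
18 | methyl (4S)-4-[(4-methoxybenzyl)oxy]-2-methylidene-3-[(methylsulfonyl)oxy]hex-5-enoate (not isolated) | C=C[C@H](OCc1ccc(OC)cc1)C(OS(C)(=O)=O)C(=C)C(=O)OC | intermediate
19 | methyl (2Z,4S)-2-(chloromethyl)-4-[(4-methoxybenzyl)oxy]hexa-2,5-dienoate | C=C[C@H](OCc1ccc(OC)cc1)/C=C(\CCl)C(=O)OC | intermediate
20 | methyl (2Z,4R)-2-(chloromethyl)-4-[(4-methoxybenzyl)oxy]-4-(1,2,4-trioxolan-3-yl)but-2-enoate (ozonide, not isolated) | C1OOC(O1)[C@H](OCc1ccc(OC)cc1)/C=C(\CCl)C(=O)OC | intermediate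
21 | methyl (2Z,4R)-2-(chloromethyl)-4-[(4-methoxybenzyl)oxy]-5-oxopent-2-enoate | O=C[C@H](OCc1ccc(OC)cc1)/C=C(\CCl)C(=O)OC | intermediate
22 | [(2E,4S,6E)-6-methyl-4,8-bis[(triethylsilyl)oxy]octa-2,6-dien-2-yl]lithium (Li cis to C4, not isolated) | CC[Si](CC)(CC)OC/C=C(\C)C[C@H](O[Si](CC)(CC)CC)/C=C(/C)[Li] | intermediate
23 | bromo[(2Z,4S,6E)-6-methyl-4,8-bis[(triethylsilyl)oxy]octa-2,6-dien-2-yl]magnesium (Mg cis to C4, not isolated) | CC[Si](CC)(CC)OC/C=C(\C)C[C@H](O[Si](CC)(CC)CC)/C=C(/C)[Mg]Br | intermediate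
24 | bromomagnesium 5-alkoxide of methyl (2Z,4R,5R,6Z,8S,10E)-2-(chloromethyl)-5-hydroxy-4-[(4-methoxybenzyl)oxy]-6,10-dimethyl-8,12-bis[(triethylsilyl)oxy]dodeca-2,6,10-trienoate (not isolated) | CC[Si](CC)(CC)OC/C=C(\C)C[C@H](O[Si](CC)(CC)CC)/C=C(/C)[C@@H](O[Mg]Br)[C@H](OCc1ccc(OC)cc1)/C=C(\CCl)C(=O)OC | intermediate
25 | methyl (2Z,4R,5R,6Z,8S,10E)-5-acetoxy-2-(chloromethyl)-4-[(4-methoxybenzyl)oxy]-6,10-dimethyl-8,12-bis[(triethylsilyl)oxy]dodeca-2,6,10-trienoate | CC[Si](CC)(CC)OC/C=C(\C)C[C@H](O[Si](CC)(CC)CC)/C=C(/C)[C@@H](OC(C)=O)[C@H](OCc1ccc(OC)cc1)/C=C(\CCl)C(=O)OC | intermediate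
26 | dimethyl(alkoxy)sulfonium chloride of the C12 alcohol of 25 (not isolated) | C[S+](C)OC/C=C(\C)C[C@H](O[Si](CC)(CC)CC)/C=C(/C)[C@@H](OC(C)=O)[C@H](OCc1ccc(OC)cc1)/C=C(\CCl)C(=O)OC.[Cl-] | intermediate
27 | methyl (2Z,4R,5R,6Z,8S,10E)-5-acetoxy-2-(chloromethyl)-4-[(4-methoxybenzyl)oxy]-6,10-dimethyl-12-oxo-8-[(triethylsilyl)oxy]dodeca-2,6,10-trienoate | O=C/C=C(\C)C[C@H](O[Si](CC)(CC)CC)/C=C(/C)[C@@H](OC(C)=O)[C@H](OCc1ccc(OC)cc1)/C=C(\CCl)C(=O)OC | intermediate
28 | methyl (2Z,4R,5R,6Z,8S,10E)-5-acetoxy-2-[(dichlorochromio)methyl]-4-[(4-methoxybenzyl)oxy]-6,10-dimethyl-12-oxo-8-[(triethylsilyl)oxy]dodeca-2,6,10-trienoate (not isolated) | O=C/C=C(\C)C[C@H](O[Si](CC)(CC)CC)/C=C(/C)[C@@H](OC(C)=O)[C@H](OCc1ccc(OC)cc1)/C=C(\C[Cr](Cl)Cl)C(=O)OC | intermediate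
29 | dichlorochromium 2-alkoxide of methyl 2-[(1S,2R,3E,6S,7Z,9R,10R)-9-acetoxy-2-hydroxy-10-[(4-methoxybenzyl)oxy]-4,8-dimethyl-6-[(triethylsilyl)oxy]cyclodeca-3,7-dien-1-yl]prop-2-enoate (not isolated) | COC(=O)C(=C)[C@H]1[C@H](O[Cr](Cl)Cl)/C=C(\C)C[C@H](O[Si](CC)(CC)CC)/C=C(/C)[C@@H](OC(C)=O)[C@@H]1OCc1ccc(OC)cc1 | intermediate
30 | (3aS,4R,5R,6Z,8S,10E,11aR)-4-[(4-methoxybenzyl)oxy]-6,10-dimethyl-3-methylidene-2-oxo-8-[(triethylsilyl)oxy]-2,3,3a,4,5,8,9,11a-octahydrocyclodeca[b]furan-5-yl acetate | C=C1C(=O)O[C@@H]2/C=C(\C)C[C@H](O[Si](CC)(CC)CC)/C=C(/C)[C@@H](OC(C)=O)[C@H](OCc3ccc(OC)cc3)[C@@H]12 | intermediate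
31 | (3aR,4R,5R,6Z,8S,10E,11aR)-4-hydroxy-6,10-dimethyl-3-methylidene-2-oxo-8-[(triethylsilyl)oxy]-2,3,3a,4,5,8,9,11a-octahydrocyclodeca[b]furan-5-yl acetate | C=C1C(=O)O[C@@H]2/C=C(\C)C[C@H](O[Si](CC)(CC)CC)/C=C(/C)[C@@H](OC(C)=O)[C@H](O)[C@@H]12 | intermediate
32 | (3aS,4R,5R,6Z,8S,10E,11aR)-5-acetoxy-6,10-dimethyl-3-methylidene-2-oxo-8-[(triethylsilyl)oxy]-2,3,3a,4,5,8,9,11a-octahydrocyclodeca[b]furan-4-yl (2Z)-2-methylbut-2-enoate | C=C1C(=O)O[C@@H]2/C=C(\C)C[C@H](O[Si](CC)(CC)CC)/C=C(/C)[C@@H](OC(C)=O)[C@H](OC(=O)/C(C)=C\C)[C@@H]12 | intermediate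
33 | (3aS,4R,5R,6Z,8S,10E,11aR)-5-acetoxy-8-hydroxy-6,10-dimethyl-3-methylidene-2-oxo-2,3,3a,4,5,8,9,11a-octahydrocyclodeca[b]furan-4-yl (2Z)-2-methylbut-2-enoate | C=C1C(=O)O[C@@H]2/C=C(\C)C[C@H](O)/C=C(/C)[C@@H](OC(C)=O)[C@H](OC(=O)/C(C)=C\C)[C@@H]12 | target

**Step count and risk**
Total steps: 17. Longest linear sequence: 11 steps (steps 1, 2, 4, 5, 6, 12–17 from but-2-yn-1-ol; the branch through steps 7–11 is equally long).

Most likely to fail, step 14 (ring closure). The sense at C6 rests on a conformational argument rather than on a simple open-chain rule, since intermolecular allylmetals of this kind usually favour the 6,7-syn adduct. The allylchromium can also lose the C8 alkoxy group by 1,4-elimination, and oligomers compete with the ten-membered ring. The fallback sets out from 27 and returns at 30, and separates ring closure from the C6 configuration. Indium powder in THF/H2O at 0.002 M closes the same C6–C7 bond under neutral aqueous conditions, where δ-alkoxy allylindiums do not eliminate and the methyl ester does not lactonise. Through the chair with C8 axial this should give the 6-epi carbocyclic hydroxy ester methyl 2-[(1S,2S,3E,6S,7Z,9R,10R)-9-acetoxy-2-hydroxy-10-[(4-methoxybenzyl)oxy]-4,8-dimethyl-6-[(triethylsilyl)oxy]cyclodeca-3,7-dien-1-yl]prop-2-enoate F1. A Mitsunobu reaction with formic acid (PPh3, DIAD, toluene, 0 °C) inverts C6 to the 2R formate F2. KHCO3 in MeOH at 0 °C removes only the formate to give the 2R hydroxy ester F3, which PPTS in CH2Cl2 closes to 30.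

Second, step 12 (fragment union). Aldehyde 21 can epimerise at C8, the organometallic can attack the chloromethyl acrylate, and chelation control may be incomplete. The fallback sets out from 11 and 21 and returns at 25, and sets C9 with a reagent instead of the chelate. The same addition quenched with aq. NH4Cl gives the C9-epimeric alcohols methyl (2Z,4R,6Z,8S,10E)-2-(chloromethyl)-5-hydroxy-4-[(4-methoxybenzyl)oxy]-6,10-dimethyl-8,12-bis[(triethylsilyl)oxy]dodeca-2,6,10-trienoate F4. Buffered Dess–Martin oxidation gives the 5-oxo enone F5, which is kept cold to protect C8. Oxazaborolidine-catalysed (Corey–Bakshi–Shibata) reduction with catecholborane at −78 °C, using the catalyst antipode that delivers hydride to the required face, gives the (5R)-alcohol F6. Ac2O in pyridine at 0 °C then gives 25.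

Third, step 16 (angeloylation). With 8-OH free, Et3N at 80 °C can cause 9→8 acetyl migration or 6,12→8,12 translactonisation, and angelates isomerise to tiglates. The fallback sets out from 31 and returns at 32, and builds the angelate double bond on the substrate. DCC with catalytic DMAP at 0 °C couples 31 with 2-[bis(2,2,2-trifluoroethoxy)phosphoryl]propanoic acid to give the 4-O-phosphonopropanoate of 31, F7. Still–Gennari olefination (KN(SiMe3)2, 18-crown-6, THF, −78 °C, acetaldehyde) then gives the Z-2-methylbut-2-enoate 32.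

**Further compounds**
F1 | step 14 | methyl 2-[(1S,2S,3E,6S,7Z,9R,10R)-9-acetoxy-2-hydroxy-10-[(4-methoxybenzyl)oxy]-4,8-dimethyl-6-[(triethylsilyl)oxy]cyclodeca-3,7-dien-1-yl]prop-2-enoate | COC(=O)C(=C)[C@H]1[C@@H](O)/C=C(\C)C[C@H](O[Si](CC)(CC)CC)/C=C(/C)[C@@H](OC(C)=O)[C@@H]1OCc1ccc(OC)cc1
F2 | step 14 | methyl 2-[(1S,2R,3E,6S,7Z,9R,10R)-9-acetoxy-2-(formyloxy)-10-[(4-methoxybenzyl)oxy]-4,8-dimethyl-6-[(triethylsilyl)oxy]cyclodeca-3,7-dien-1-yl]prop-2-enoate | COC(=O)C(=C)[C@H]1[C@H](OC=O)/C=C(\C)C[C@H](O[Si](CC)(CC)CC)/C=C(/C)[C@@H](OC(C)=O)[C@@H]1OCc1ccc(OC)cc1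
F3 | step 14 | methyl 2-[(1S,2R,3E,6S,7Z,9R,10R)-9-acetoxy-2-hydroxy-10-[(4-methoxybenzyl)oxy]-4,8-dimethyl-6-[(triethylsilyl)oxy]cyclodeca-3,7-dien-1-yl]prop-2-enoate | COC(=O)C(=C)[C@H]1[C@H](O)/C=C(\C)C[C@H](O[Si](CC)(CC)CC)/C=C(/C)[C@@H](OC(C)=O)[C@@H]1OCc1ccc(OC)cc1
F4 | step 12 | methyl (2Z,4R,6Z,8S,10E)-2-(chloromethyl)-5-hydroxy-4-[(4-methoxybenzyl)oxy]-6,10-dimethyl-8,12-bis[(triethylsilyl)oxy]dodeca-2,6,10-trienoate (both C5 epimers) | CC[Si](CC)(CC)OC/C=C(\C)C[C@H](O[Si](CC)(CC)CC)/C=C(/C)C(O)[C@H](OCc1ccc(OC)cc1)/C=C(\CCl)C(=O)OC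
F5 | step 12 | methyl (2Z,4R,6Z,8S,10E)-2-(chloromethyl)-4-[(4-methoxybenzyl)oxy]-6,10-dimethyl-5-oxo-8,12-bis[(triethylsilyl)oxy]dodeca-2,6,10-trienoate | CC[Si](CC)(CC)OC/C=C(\C)C[C@H](O[Si](CC)(CC)CC)/C=C(/C)C(=O)[C@H](OCc1ccc(OC)cc1)/C=C(\CCl)C(=O)OC
F6 | step 12 | methyl (2Z,4R,5R,6Z,8S,10E)-2-(chloromethyl)-5-hydroxy-4-[(4-methoxybenzyl)oxy]-6,10-dimethyl-8,12-bis[(triethylsilyl)oxy]dodeca-2,6,10-trienoate | CC[Si](CC)(CC)OC/C=C(\C)C[C@H](O[Si](CC)(CC)CC)/C=C(/C)[C@@H](O)[C@H](OCc1ccc(OC)cc1)/C=C(\CCl)C(=O)OC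
F7 | step 16 | 2-[bis(2,2,2-trifluoroethoxy)phosphoryl]propanoate of the 4-hydroxyl of 31 (2-O-TES 8-O-phosphonopropanoyl germacranolide) | C=C1C(=O)O[C@@H]2/C=C(\C)C[C@H](O[Si](CC)(CC)CC)/C=C(/C)[C@@H](OC(C)=O)[C@H](OC(=O)C(C)P(=O)(OCC(F)(F)F)OCC(F)(F)F)[C@@H]12
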